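**Plan**
- Retrosynthetic cuts: the C2′–C3′ bond of the trienamide (alkenylstannane + iododienamide), the C2–N enamide bond, the two C–O bonds of the oxirane (C5–O and C6–O), and the C4–C1′ bond (acetylide onto a quinone monoketal).
- Forward order: the six-membered ring is bought as p-benzoquinone monoketal; acetylide addition and ketal hydrolysis give a prochiral alkynyl p-quinol; the oxirane is the only ring formed (step 3); C2 is then iodinated and amidated; the alkyne is unmasked, hydrostannylated and joined to the lower chain by Stille coupling. The cyclohexyl and cyclopentenone rings enter intact.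
- Enabling feature: with the ring numbered C1 (C=O), C2 (C–N), C3, C4 (C–OH), C5 and C6 (oxirane), removal of the C2 amide leaves a 4-substituted 4-hydroxycyclohexa-2,5-dienone. Its enone arms C2=C3 and C5=C6 are enantiotopic, and both are allylic to the C4 hydroxyl, which can carry the oxidant to either one.
- Stereochemistry: C4, C5 and C6 are all set in step 3. The oxirane is cis and syn to the hydroxyl because the peroxide is delivered from the metal held by the C4 oxygen; the absolute sense comes from the tartrate. Alkene geometry comes from HWE and Takai olefination, syn-hydrostannylation and stereoretentive Stille coupling.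
- The quinol is reached by acetylide addition to the monoketal, not by oxidising an alkynylphenol, because that addition is the more reliable entry; the C-silyl group keeps the alkyne silent through iodination and copper chemistry.

Key step: step 3

Assumption: for this cyclic tertiary dialkenyl carbinol the sense of arm selection by a given tartrate cannot be predicted with confidence; the diisopropyl tartrate enantiomer used is the one that, in a trial run, gives the epoxy quinol in the configuration drawn.

Numbering remark: in every compound from the epoxidation onward the ring locants are those of the plan (C1 ketone, C2, C3, C4 carbinol, C5/C6 oxirane). The C4 descriptor is S for the alkynyl and stannylvinyl compounds and R for the trienyl target; this is a change of CIP priority only, not of geometry.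

**Step 1**
Reactants: 1 4,4-dimethoxycyclohexa-2,5-dien-1-one (p-benzoquinone mono(dimethyl ketal)); 2 (trimethylsilyl)acetylene
Product: 4 4,4-dimethoxy-1-[(trimethylsilyl)ethynyl]cyclohexa-2,5-dien-1-ol, via lithium (trimethylsilyl)acetylide 3 (not isolated)
Conditions: 2, n-BuLi, THF, −78 °C; then 1, −78 → −40 °C; H2O
Reagents that add atoms: none
Why: 1,2-addition of a lithium acetylide to the only free carbonyl of a quinone monoketal is a standard entry to masked p-quinols, the ketal blocking the second carbonyl; no stereocentre is formed.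

**Step 2**
Reactants: 4 4,4-dimethoxy-1-[(trimethylsilyl)ethynyl]cyclohexa-2,5-dien-1-ol
Product: 5 4-hydroxy-4-[(trimethylsilyl)ethynyl]cyclohexa-2,5-dien-1-one
Conditions: PPTS (20 mol %), acetone/H2O (5:1), rt
Reagents that add atoms: water, O
Why: acid-catalysed ketal hydrolysis proceeds through the doubly vinylogous oxocarbenium ion at the ketal carbon, and the weak acid should leave the tertiary carbinol un-ionised (no dienone–phenol rearrangement) and the C–Si bond intact.

**Step 3**
Reactants: 5 4-hydroxy-4-[(trimethylsilyl)ethynyl]cyclohexa-2,5-dien-1-one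
Product: 6 (4S,5S,6R)-5,6-epoxy-4-hydroxy-4-[(trimethylsilyl)ethynyl]cyclohex-2-en-1-one (hydroxyl and oxirane oxygen syn)
Conditions: Ti(OiPr)4 (1.1 equiv), DIPT (1.3 equiv, the enantiomer that furnishes (4S,5S,6R)-6), TBHP (1.2 equiv, in decane), 4 Å MS, CH2Cl2, −20 °C
Reagents that add atoms: tert-butyl hydroperoxide, CC(C)(C)OO
Why: The tertiary C4 hydroxyl exchanges onto the tartrate-bearing titanium centre that also carries the η2-bound tert-butylperoxide; the metal-bound peroxide oxygen adds in conjugate fashion to C5 of one enone arm and the resulting C6 titanium enolate attacks the same oxygen with loss of tert-butoxide, so C5–O and C6–O form in one metal-held sequence. The closest known reactions are the hydroxyl-directed Ti(OiPr)4/TBHP nucleophilic epoxidation of γ-hydroxy enones and p-quinols, the tartrate-mediated asymmetric nucleophilic epoxidation of hydroxyl-bearing cyclohexadienones, and the Sharpless-type choice between enantiotopic alkenes of a dialkenyl carbinol. The oxirane closes by a 3-exo-tet displacement at the peroxide oxygen (Weitz–Scheffer-type closure). C5 and C6 are necessarily cis and are placed syn to the C4 oxygen because the oxidant is delivered from the metal bound to that oxygen, whereas C4 becomes a stereocentre only through the choice of arm, which the chiral tartrate makes. The step needs arm selectivity, syn facial selectivity and mono-epoxidation: the first rests on the ligand, the second on the C4–O–Ti tether and the third on the limited charge of peroxide at low temperature, with the corollary that any second directed epoxidation should consume the minor enantiomer faster and so raise the enantiomeric purity of 6; the silylalkyne is not electrophilic and should stay untouched.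

**Step 4**
Reactants: 6 (4S,5S,6R)-5,6-epoxy-4-hydroxy-4-[(trimethylsilyl)ethynyl]cyclohex-2-en-1-one
Product: 7 (4S,5S,6R)-5,6-epoxy-4-hydroxy-2-iodo-4-[(trimethylsilyl)ethynyl]cyclohex-2-en-1-one
Conditions: I2, pyridine, CH2Cl2, 0 °C → rt
Reagents that add atoms: iodine, II
Why: Johnson-type α-iodination (conjugate addition of pyridine at C3, iodination of the enolate at C2, elimination of pyridine) is well established for 4-oxygenated 5,6-epoxycyclohexenones, and the single remaining enone leaves no regiochemical choice.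

**Step 5**
Reactants: 8 cyclohexanecarboxaldehyde; 9 triethyl (E)-4-phosphonocrotonate
Product: 10 ethyl (2E,4E)-5-cyclohexylpenta-2,4-dienoate
Conditions: LiHMDS, THF, −78 °C → rt
Reagents that add atoms: none
Why: the vinylogous Horner–Wadsworth–Emmons olefination with a stabilised allylic phosphonate anion should form the new C4=C5 bond with E geometry while the E C2=C3 bond of the reagent is retained.

**Step 6**
Reactants: 10 ethyl (2E,4E)-5-cyclohexylpenta-2,4-dienoate
Product: 11 (2E,4E)-5-cyclohexylpenta-2,4-dienamide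
Conditions: AlMe3, NH4Cl, toluene, 0 → 50 °C; aq. HCl work-up
Reagents that add atoms: ammonium chloride, [NH4+].[Cl-]
Why: Weinreb aminolysis with the aluminium amide generated from AlMe3 and NH4Cl converts esters directly into primary amides by attack at the acyl carbon, without conjugate addition to the dienoate.

**Step 7**
Reactants: 7 (4S,5S,6R)-5,6-epoxy-4-hydroxy-2-iodo-4-[(trimethylsilyl)ethynyl]cyclohex-2-en-1-one; 11 (2E,4E)-5-cyclohexylpenta-2,4-dienamide
Product: 12 (2E,4E)-5-cyclohexyl-N-{(4S,5S,6R)-5,6-epoxy-4-hydroxy-1-oxo-4-[(trimethylsilyl)ethynyl]cyclohex-2-en-2-yl}penta-2,4-dienamide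
Conditions: CuI (10 mol %), N,N′-dimethylethylenediamine (20 mol %), Cs2CO3, THF, 50 °C
Reagents that add atoms: none
Why: the copper-catalysed Goldberg–Buchwald amidation of vinyl iodides is established for α-iodoenones, the primary amide N–H being the most acidic and least hindered nucleophile present, and the three stereocentres are not involved.

**Step 8**
Reactants: 12 (2E,4E)-5-cyclohexyl-N-{(4S,5S,6R)-5,6-epoxy-4-hydroxy-1-oxo-4-[(trimethylsilyl)ethynyl]cyclohex-2-en-2-yl}penta-2,4-dienamide
Product: 13 (2E,4E)-5-cyclohexyl-N-[(4S,5S,6R)-5,6-epoxy-4-ethynyl-4-hydroxy-1-oxocyclohex-2-en-2-yl]penta-2,4-dienamide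
Conditions: TBAF, AcOH (1:1), THF, 0 °C
Reagents that add atoms: none
Why: fluoride-induced protiodesilylation of an alkynylsilane is fast at 0 °C, and buffering with acetic acid keeps the medium non-basic for the oxirane, the enone and the enamide.

**Step 9**
Reactants: 13 (2E,4E)-5-cyclohexyl-N-[(4S,5S,6R)-5,6-epoxy-4-ethynyl-4-hydroxy-1-oxocyclohex-2-en-2-yl]penta-2,4-dienamide
Product: 14 (2E,4E)-5-cyclohexyl-N-{(4S,5S,6R)-5,6-epoxy-4-hydroxy-1-oxo-4-[(E)-2-(tributylstannyl)ethenyl]cyclohex-2-en-2-yl}penta-2,4-dienamide
Conditions: Bu3SnH (slow addition), PdCl2(PPh3)2 (3 mol %), THF, 0 °C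
Reagents that add atoms: tributyltin hydride, CCCC[SnH](CCCC)CCCC
Why: palladium-catalysed hydrostannylation adds Sn–H syn across the terminal alkyne, the quaternary propargylic carbon steering tin to the terminal carbon to give the E-alkenylstannane, and the alkyne is expected to react faster than the electron-rich amido-enone.

**Step 10**
Reactants: 15 ethyl (E)-4-oxobut-2-enoate
Product: 16 ethyl (2E,4E)-5-iodopenta-2,4-dienoate
Conditions: CrCl2, CHI3, THF/dioxane, 0 °C → rt
Reagents that add atoms: iodoform, IC(I)I
Why: Takai iodo-olefination of the aldehyde through a geminal dichromium species should give the E-iodoalkene selectively and leaves the enoate untouched.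

**Step 11**
Reactants: 16 ethyl (2E,4E)-5-iodopenta-2,4-dienoate
Product: 17 (2E,4E)-5-iodopenta-2,4-dienoic acid
Conditions: LiOH, THF/H2O, 0 °C → rt; then 1 M HCl
Reagents that add atoms: lithium hydroxide, [Li+].[OH-]
Why: ester saponification by hydroxide at the acyl carbon is straightforward, and the alkenyl iodide is inert to cold aqueous LiOH.

**Step 12**
Reactants: 18 cyclopentane-1,3-dione
Product: 19 2-nitrocyclopentane-1,3-dione
Conditions: fuming HNO3, Et2O, 0 °C
Reagents that add atoms: nitric acid, O[N+](=O)[O-]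
Why: electrophilic nitration of the enol of a cyclic 1,3-dione takes place at C2, the only nucleophilic carbon.

**Step 13**
Reactants: 19 2-nitrocyclopentane-1,3-dione
Product: 20 2-amino-3-hydroxycyclopent-2-en-1-one hydrochloride
Conditions: H2 (1 atm), 10% Pd/C, HCl, MeOH, rt
Reagents that add atoms: hydrogen chloride, Cl
Why: catalytic hydrogenation reduces the nitro group to the amine, which is trapped as its hydrochloride so that the air-sensitive, self-condensing free aminodione is never handled.

**Step 14**
Reactants: 17 (2E,4E)-5-iodopenta-2,4-dienoic acid; 20 2-amino-3-hydroxycyclopent-2-en-1-one hydrochloride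
Product: 22 (2E,4E)-N-(2-hydroxy-5-oxocyclopent-1-en-1-yl)-5-iodopenta-2,4-dienamide, via (2E,4E)-5-iodopenta-2,4-dienoyl chloride 21 (not isolated)
Conditions: (COCl)2, DMF (cat.), CH2Cl2, 0 °C → rt; then 20, pyridine, CH2Cl2/DMF, 0 °C → rt
Reagents that add atoms: none
Why: Vilsmeier-type activation gives the acid chloride, which acylates the liberated amine (amide formation via acid chloride); any O-acylated enol should transfer its acyl group to nitrogen or be cleaved on aqueous work-up.

**Step 15**
Reactants: 14 (2E,4E)-5-cyclohexyl-N-{(4S,5S,6R)-5,6-epoxy-4-hydroxy-1-oxo-4-[(E)-2-(tributylstannyl)ethenyl]cyclohex-2-en-2-yl}penta-2,4-dienamide; 22 (2E,4E)-N-(2-hydroxy-5-oxocyclopent-1-en-1-yl)-5-iodopenta-2,4-dienamide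
Product: 23 (2E,4E)-5-cyclohexyl-N-{(4R,5S,6R)-5,6-epoxy-4-hydroxy-4-[(1E,3E,5E)-7-[(2-hydroxy-5-oxocyclopent-1-en-1-yl)amino]-7-oxohepta-1,3,5-trien-1-yl]-1-oxocyclohex-2-en-2-yl}penta-2,4-dienamide (CNP0111189.1)
Conditions: Pd2(dba)3·CHCl3 (5 mol %), AsPh3 (20 mol %), NMP, rt, dark
Reagents that add atoms: none
Why: Stille coupling of an alkenylstannane with an alkenyl iodide forms the C2′–C3′ bond with retention of both alkene geometries under neutral, room-temperature conditions that should tolerate the oxirane, the tertiary alcohol and the acidic enol of the aminocyclopentenone.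

**Compound list**
1 | 4,4-dimethoxycyclohexa-2,5-dien-1-one | O=C1C=CC(OC)(OC)C=C1 | starting material
2 | (trimethylsilyl)acetylene | C#C[Si](C)(C)C | starting material
3 | lithium (trimethylsilyl)acetylide | [Li]C#C[Si](C)(C)C | intermediate
4 | 4,4-dimethoxy-1-[(trimethylsilyl)ethynyl]cyclohexa-2,5-dien-1-ol | COC1(OC)C=CC(O)(C#C[Si](C)(C)C)C=C1 | intermediate
5 | 4-hydroxy-4-[(trimethylsilyl)ethynyl]cyclohexa-2,5-dien-1-one | O=C1C=CC(O)(C#C[Si](C)(C)C)C=C1 | intermediate
6 | (4S,5S,6R)-5,6-epoxy-4-hydroxy-4-[(trimethylsilyl)ethynyl]cyclohex-2-en-1-one | C1=C[C@](O)(C#C[Si](C)(C)C)[C@H]2O[C@H]2C1=O | intermediate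
7 | (4S,5S,6R)-5,6-epoxy-4-hydroxy-2-iodo-4-[(trimethylsilyl)ethynyl]cyclohex-2-en-1-one | IC1=C[C@](O)(C#C[Si](C)(C)C)[C@H]2O[C@H]2C1=O | intermediate
8 | cyclohexanecarboxaldehyde | O=CC1CCCCC1 | starting material
9 | triethyl (E)-4-phosphonocrotonate | CCOC(=O)/C=C/CP(=O)(OCC)OCC | starting material
10 | ethyl (2E,4E)-5-cyclohexylpenta-2,4-dienoate | CCOC(=O)/C=C/C=C/C1CCCCC1 | intermediate
11 | (2E,4E)-5-cyclohexylpenta-2,4-dienamide | NC(=O)/C=C/C=C/C1CCCCC1 | intermediate
12 | (2E,4E)-5-cyclohexyl-N-{(4S,5S,6R)-5,6-epoxy-4-hydroxy-1-oxo-4-[(trimethylsilyl)ethynyl]cyclohex-2-en-2-yl}penta-2,4-dienamide | O=C(/C=C/C=C/C1CCCCC1)NC1=C[C@](O)(C#C[Si](C)(C)C)[C@H]2O[C@H]2C1=O | intermediate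
13 | (2E,4E)-5-cyclohexyl-N-[(4S,5S,6R)-5,6-epoxy-4-ethynyl-4-hydroxy-1-oxocyclohex-2-en-2-yl]penta-2,4-dienamide | O=C(/C=C/C=C/C1CCCCC1)NC1=C[C@](O)(C#C)[C@H]2O[C@H]2C1=O | intermediate
14 | (2E,4E)-5-cyclohexyl-N-{(4S,5S,6R)-5,6-epoxy-4-hydroxy-1-oxo-4-[(E)-2-(tributylstannyl)ethenyl]cyclohex-2-en-2-yl}penta-2,4-dienamide | O=C(/C=C/C=C/C1CCCCC1)NC1=C[C@](O)(/C=C/[Sn](CCCC)(CCCC)CCCC)[C@H]2O[C@H]2C1=O | intermediate
15 | ethyl (E)-4-oxobut-2-enoate | CCOC(=O)/C=C/C=O | starting material
16 | ethyl (2E,4E)-5-iodopenta-2,4-dienoate | CCOC(=O)/C=C/C=C/I | intermediate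
17 | (2E,4E)-5-iodopenta-2,4-dienoic acid | OC(=O)/C=C/C=C/I | intermediate
18 | cyclopentane-1,3-dione | O=C1CCC(=O)C1 | starting material
19 | 2-nitrocyclopentane-1,3-dione | O=C1CCC(=O)C1[N+](=O)[O-] | intermediate
20 | 2-amino-3-hydroxycyclopent-2-en-1-one hydrochloride | Cl.NC1=C(O)CCC1=O | intermediate
21 | (2E,4E)-5-iodopenta-2,4-dienoyl chloride | ClC(=O)/C=C/C=C/I | intermediate
22 | (2E,4E)-N-(2-hydroxy-5-oxocyclopent-1-en-1-yl)-5-iodopenta-2,4-dienamide | O=C(/C=C/C=C/I)NC1=C(O)CCC1=O | intermediate
23 | (2E,4E)-5-cyclohexyl-N-{(4R,5S,6R)-5,6-epoxy-4-hydroxy-4-[(1E,3E,5E)-7-[(2-hydroxy-5-oxocyclopent-1-en-1-yl)amino]-7-oxohepta-1,3,5-trien-1-yl]-1-oxocyclohex-2-en-2-yl}penta-2,4-dienamide | O=C(/C=C/C=C/C1CCCCC1)NC1=C[C@](O)(/C=C/C=C/C=C/C(=O)NC2=C(O)CCC2=O)[C@H]2O[C@H]2C1=O | target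

**Step count**
Total: 15 steps. Longest linear sequence: 8 steps (1, 2, 3, 4, 7, 8, 9, 15), with the upper amide (steps 5–6) and the lower iododienamide (steps 10–14) made in parallel.

**Steps most likely to fail**

Step 3. The tartrate may discriminate poorly between the two enantiotopic enone arms, the hindered tertiary alkoxide may exchange onto titanium too slowly for useful turnover, or oxidation may run on to the bis-epoxide. The fallback reverses the order of oxidation and C–C bond formation, so that the absolute configuration is set on the ketal by a catalyst and the hydroxyl configuration follows from it. Setting out from 1, nucleophilic epoxidation with TBHP and aqueous NaOH in toluene under a cinchona-derived quaternary ammonium phase-transfer catalyst (the pseudoenantiomer chosen for the required sense) would give (1S,6R)-5,5-dimethoxy-7-oxabicyclo[4.1.0]hept-3-en-2-one F1. Addition of 3 in THF at −78 °C to the ketone, from the face opposite the oxirane, would give (1S,2S,6R)-5,5-dimethoxy-2-[(trimethylsilyl)ethynyl]-7-oxabicyclo[4.1.0]hept-3-en-2-ol F2, with hydroxyl and oxirane oxygen syn. Hydrolysis of the ketal (montmorillonite K10, CH2Cl2, rt) rejoins the route at 6.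

Step 7. The hydroxy epoxy enone may decompose under carbonate and copper at 50 °C, the alkynyl silyl group may be lost with ensuing copper acetylide coupling to the vinyl iodide, or the tertiary alkoxide may compete as nucleophile. The fallback installs the amide before the ring is oxidised. Setting out from 11, copper-catalysed N-arylation with 2-bromo-1,4-dimethoxybenzene (CuI, N,N′-dimethylethylenediamine, K2CO3, toluene, 110 °C) would give (2E,4E)-5-cyclohexyl-N-(2,5-dimethoxyphenyl)penta-2,4-dienamide F3. Oxidation with PhI(OAc)2 in MeOH would give the amido quinone monoketal (2E,4E)-5-cyclohexyl-N-(6,6-dimethoxy-3-oxocyclohexa-1,4-dien-1-yl)penta-2,4-dienamide F4. Phase-transfer asymmetric nucleophilic epoxidation (TBHP, NaOH, cinchona-derived ammonium salt) should attack only the unsubstituted enone bond, giving (2E,4E)-5-cyclohexyl-N-[(1R,6S)-2,2-dimethoxy-5-oxo-7-oxabicyclo[4.1.0]hept-3-en-3-yl]penta-2,4-dienamide F5. Excess 3 would add to the ketone anti to the oxirane, giving (2E,4E)-5-cyclohexyl-N-[(1R,5S,6S)-5-hydroxy-2,2-dimethoxy-5-[(trimethylsilyl)ethynyl]-7-oxabicyclo[4.1.0]hept-3-en-3-yl]penta-2,4-dienamide F6. Ketal hydrolysis on montmorillonite K10 rejoins the route at 12. The cost is that the stereocentres then come from catalyst-controlled epoxidation of the ketal, not from the quinol.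

Step 9. The tin hydride/palladium hydride may reduce the enone in conjugate fashion or open the oxirane reductively, some internal (α) stannane may form, and the product may protodestannylate on silica. The fallback replaces tin by silicon. Setting out from 13, platinum-catalysed hydrosilylation with benzyldimethylsilane (Pt(dvds), P(t-Bu)3, THF, rt), which is selective for alkynes over carbonyl groups and gives the E-β isomer, would give (2E,4E)-N-{(4S,5S,6R)-4-[(E)-2-(benzyldimethylsilyl)ethenyl]-5,6-epoxy-4-hydroxy-1-oxocyclohex-2-en-2-yl}-5-cyclohexylpenta-2,4-dienamide F7. Fluoride-promoted Hiyama–Denmark coupling with 22 (TBAF, Pd2(dba)3, THF, rt) then arrives directly at 23.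

**Further compounds**
F1 | step 3 | (1S,6R)-5,5-dimethoxy-7-oxabicyclo[4.1.0]hept-3-en-2-one | C1=CC(=O)[C@H]2O[C@H]2C1(OC)OC
F2 | step 3 | (1S,2S,6R)-5,5-dimethoxy-2-[(trimethylsilyl)ethynyl]-7-oxabicyclo[4.1.0]hept-3-en-2-ol | C1=C[C@](O)(C#C[Si](C)(C)C)[C@H]2O[C@H]2C1(OC)OC
F3 | step 7 | (2E,4E)-5-cyclohexyl-N-(2,5-dimethoxyphenyl)penta-2,4-dienamide | COc1ccc(OC)c(NC(=O)/C=C/C=C/C2CCCCC2)c1
F4 | step 7 | (2E,4E)-5-cyclohexyl-N-(6,6-dimethoxy-3-oxocyclohexa-1,4-dien-1-yl)penta-2,4-dienamide | O=C(/C=C/C=C/C1CCCCC1)NC1=CC(=O)C=CC1(OC)OC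
F5 | step 7 | (2E,4E)-5-cyclohexyl-N-[(1R,6S)-2,2-dimethoxy-5-oxo-7-oxabicyclo[4.1.0]hept-3-en-3-yl]penta-2,4-dienamide | O=C(/C=C/C=C/C1CCCCC1)NC1=CC(=O)[C@H]2O[C@H]2C1(OC)OC
F6 | step 7 | (2E,4E)-5-cyclohexyl-N-[(1R,5S,6S)-5-hydroxy-2,2-dimethoxy-5-[(trimethylsilyl)ethynyl]-7-oxabicyclo[4.1.0]hept-3-en-3-yl]penta-2,4-dienamide | O=C(/C=C/C=C/C1CCCCC1)NC1=C[C@](O)(C#C[Si](C)(C)C)[C@H]2O[C@H]2C1(OC)OC
F7 | step 9 | (2E,4E)-N-{(4S,5S,6R)-4-[(E)-2-(benzyldimethylsilyl)ethenyl]-5,6-epoxy-4-hydroxy-1-oxocyclohex-2-en-2-yl}-5-cyclohexylpenta-2,4-dienamide | O=C(/C=C/C=C/C1CCCCC1)NC1=C[C@](O)(/C=C/[Si](C)(C)Cc2ccccc2)[C@H]2O[C@H]2C1=O
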